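**Plan**

- Retrosynthesis: (1) both phenols are unmasked last from benzyl ethers; (2) the oxolane is opened at the O–CH2 bond on the carbinol side, and its other CH2 is raised to a carboxyl closed onto the benzylic oxygen, so the oxolane is traded for a γ-lactone; (3) in that lactone the ArCH2–C(α) bond is cut to a lactone enolate and an isovanillyl bromide; (4) the lactone is cut by an aldol disconnection into a succinate imide and O-benzylisovanillin.
- Enabling feature: the benzylic carbinol oxygen stands 1,4 to the ring CH2 beside the benzyl-bearing carbon. That carbon can therefore be the α-carbon of a 5-aryl-γ-butyrolactone, and a 3,4-trans relationship in this lactone is the 3,4-cis relationship of the oxolane once the ring is switched.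
- Forward: anti-aldol and closure of the γ-lactone (temporary ring); union of the two aryl halves by α-benzylation; acid-to-alcohol reduction and mesylation; reductive ring switch that destroys the lactone and closes the oxolane; debenzylation.
- Stereochemistry: the oxazolidinone auxiliary sets the carbinol carbon and its neighbour in the anti-aldol; the lactone ring relays this to the third centre in the benzylation; no stereocentre is a reacting carbon afterwards.

Key step: step 5

Assumption: the magnesium-catalysed anti-aldol of the (S)-imide is taken to follow the chelated (Z)-enolate model, with the aldehyde adding to the enolate face remote from the 4-benzyl group (the face used in alkylations of this auxiliary); if the sense were opposite, the (R)-auxiliary would be used.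

**Route**

Step 1
Reactants: 1 (S)-4-benzyl-1,3-oxazolidin-2-one; 2 methyl 4-chloro-4-oxobutanoate
Product: 4 methyl 4-[(4S)-4-benzyl-2-oxo-1,3-oxazolidin-3-yl]-4-oxobutanoate, via N-lithio oxazolidinone 3 (not isolated)
Conditions: n-BuLi, THF, −78 °C; then 2, −78 → 0 °C
Reagents that add atoms: none
Why: N-acylation of a lithiated oxazolidinone by an acid chloride is the standard entry to Evans imides, the acyl chloride end of 2 reacting far faster than its methyl ester; no stereocentre is formed.

Step 2
Reactants: 4 methyl 4-[(4S)-4-benzyl-2-oxo-1,3-oxazolidin-3-yl]-4-oxobutanoate; 5 3-(benzyloxy)-4-methoxybenzaldehyde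
Product: 8 (4S)-4-benzyl-3-{[(2S,3R)-2-[3-(benzyloxy)-4-methoxyphenyl]-5-oxooxolan-3-yl]carbonyl}-1,3-oxazolidin-2-one (aryl and acyl groups cis), via silyl ether aldol adduct 6 (not isolated), via hydroxy ester aldol adduct 7 (not isolated)
Conditions: MgCl2 (20 mol%), Et3N, TMSCl, EtOAc, rt; then 1 M HCl/THF, rt; then PPTS (cat.), PhMe, 50 °C
Reagents that add atoms: none
Why: Evans-type magnesium halide-catalysed direct anti-aldol, in which soft enolisation of the Mg-chelated imide (not of the remote ester) gives the (Z)-enolate, the non-enolisable aldehyde adds through a boat-like transition state on the face remote from the 4-benzyl group so that the auxiliary sets both new centres (3R,4S, anti), silylation drives turnover, and after mild desilylation the γ-hydroxy ester closes by acid-catalysed transesterification to the five-membered lactone.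

Step 3
Reactants: 8 (4S)-4-benzyl-3-{[(2S,3R)-2-[3-(benzyloxy)-4-methoxyphenyl]-5-oxooxolan-3-yl]carbonyl}-1,3-oxazolidin-2-one
Product: 10 (2S,3R)-2-[3-(benzyloxy)-4-methoxyphenyl]-5-oxooxolane-3-carboxylic acid (cis), via lithium peroxycarboxylate 9 (not isolated)
Conditions: LiOH, H2O2, THF/H2O (3:1), 0 °C; aq. Na2SO3; then 1 M HCl to pH 2
Reagents that add atoms: hydrogen peroxide, OO
Why: Hydroperoxide attacks the exocyclic imide carbonyl selectively (standard LiOOH cleavage of Evans imides), the cold medium should leave the epimerisable carbon next to the carbonyl untouched, sulfite reduces the peracid and acidification re-closes any opened lactone, so no stereocentre is formed or lost and auxiliary 1 is recovered.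

Step 4
Reactants: 11 [3-(benzyloxy)-4-methoxyphenyl]methanol
Product: 12 2-(benzyloxy)-4-(bromomethyl)-1-methoxybenzene
Conditions: PBr3, Et2O, 0 °C
Reagents that add atoms: phosphorus tribromide, BrP(Br)Br
Why: Standard conversion of an electron-rich benzylic alcohol into its bromide by SN2 displacement on the phosphite ester; no stereocentre, and the bromide is used freshly prepared.

Step 5
Reactants: 10 (2S,3R)-2-[3-(benzyloxy)-4-methoxyphenyl]-5-oxooxolane-3-carboxylic acid; 12 2-(benzyloxy)-4-(bromomethyl)-1-methoxybenzene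
Product: 14 (2S,3R,4R)-4-[3-(benzyloxy)-4-methoxybenzyl]-2-[3-(benzyloxy)-4-methoxyphenyl]-5-oxooxolane-3-carboxylic acid, via disodium carboxylate enolate 13 (not isolated)
Conditions: NaHMDS (2.3 equiv), THF, −78 °C; then 12, −78 → −40 °C; 1 M HCl
Reagents that add atoms: none
Why: Two equivalents of amide base give the carboxylate–lactone enolate dianion 13, metalated only at the lactone α-CH2 because the carboxylate suppresses deprotonation (and Stobbe-type β-elimination of the ring oxygen) at its own α-carbon, and the enolate carbon then displaces bromide from 12 in an SN2 C-alkylation. The closest known reaction type is the trans-selective α-alkylation of paraconic acid dianions and of β-substituted γ-butyrolactone enolates. No ring is closed. The one new stereocentre, the carbon that receives the arylmethyl group, is controlled by the ring: the carboxylate on the neighbouring carbon and the aryl group one carbon further lie on the same face of the nearly planar enolate, so the electrophile should enter from the opposite face, trans to the carboxylate. Because that carboxyl carbon later becomes a ring CH2 of the oxolane while the carbinol carbon leaves the ring, this 3,4-trans lactone relationship is the 3,4-cis relationship of the target. The step needs mono C-alkylation over O-alkylation, which the far more nucleophilic enolate carbon, the low temperature and a near-stoichiometric amount of bromide should secure.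

Step 6
Reactants: 14 (2S,3R,4R)-4-[3-(benzyloxy)-4-methoxybenzyl]-2-[3-(benzyloxy)-4-methoxyphenyl]-5-oxooxolane-3-carboxylic acid
Product: 15 (3R,4S,5S)-3-[3-(benzyloxy)-4-methoxybenzyl]-5-[3-(benzyloxy)-4-methoxyphenyl]-4-(hydroxymethyl)oxolan-2-one
Conditions: BH3·SMe2, THF, 0 °C → rt; MeOH
Reagents that add atoms: none
Why: Borane reduces a carboxylic acid through its acyloxyborane much faster than a lactone or benzyl ethers (chemoselective borane reduction, standard in paraconic acid and lignan chemistry), so the primary alcohol should form with the three stereocentres untouched.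

Step 7
Reactants: 15 (3R,4S,5S)-3-[3-(benzyloxy)-4-methoxybenzyl]-5-[3-(benzyloxy)-4-methoxyphenyl]-4-(hydroxymethyl)oxolan-2-one
Product: 16 [(2S,3S,4R)-4-[3-(benzyloxy)-4-methoxybenzyl]-2-[3-(benzyloxy)-4-methoxyphenyl]-5-oxooxolan-3-yl]methyl methanesulfonate
Conditions: MsCl, Et3N, CH2Cl2, −20 → 0 °C
Reagents that add atoms: methanesulfonyl chloride, CS(=O)(=O)Cl
Why: Sulfene-type mesylation of the only free (primary) hydroxyl is fast at low temperature, which should outrun base-induced translactonisation and makes the hydroxymethyl carbon the electrophile for the ring switch; no stereocentre is touched.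

Step 8
Reactants: 16 [(2S,3S,4R)-4-[3-(benzyloxy)-4-methoxybenzyl]-2-[3-(benzyloxy)-4-methoxyphenyl]-5-oxooxolan-3-yl]methyl methanesulfonate
Product: 18 (S)-[3-(benzyloxy)-4-methoxyphenyl]{(3S,4R)-4-[3-(benzyloxy)-4-methoxybenzyl]oxolan-3-yl}methanol, via diol mesylate 17 (not isolated)
Conditions: LiBH4, THF, 0 °C → rt; then K2CO3, MeOH, 40 °C
Reagents that add atoms: none
Why: Lithium borohydride reduces the lactone to the diol much faster than it displaces a primary mesylate, and of the two hydroxyls set free only the primary one can reach the CH2OMs carbon by a 5-exo-tet Williamson closure (the benzylic oxygen could only form an oxetane), so the oxolane should close with the benzylic alcohol left free and all stereocentres retained.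

Step 9
Reactants: 18 (S)-[3-(benzyloxy)-4-methoxyphenyl]{(3S,4R)-4-[3-(benzyloxy)-4-methoxybenzyl]oxolan-3-yl}methanol
Product: 19 5-{[(3R,4S)-4-[(S)-hydroxy(3-hydroxy-4-methoxyphenyl)methyl]oxolan-3-yl]methyl}-2-methoxyphenol (CNP0108210.1)
Conditions: H2 (1 atm), 10% Pd/C, EtOAc, rt
Reagents that add atoms: none
Why: Hydrogenolysis of aryl benzyl ethers over Pd/C in a neutral aprotic solvent is much faster than C–O hydrogenolysis of a secondary benzylic alcohol, so stopping after two equivalents of hydrogen should release both phenols and keep the carbinol and its configuration.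

**Compound list**

1 | (S)-4-benzyl-1,3-oxazolidin-2-one | O=C1N[C@@H](Cc2ccccc2)CO1 | starting material
2 | methyl 4-chloro-4-oxobutanoate | COC(=O)CCC(=O)Cl | starting material
3 | N-lithio-(S)-4-benzyl-1,3-oxazolidin-2-one | [Li+].O=C1[N-][C@@H](Cc2ccccc2)CO1 | intermediate
4 | methyl 4-[(4S)-4-benzyl-2-oxo-1,3-oxazolidin-3-yl]-4-oxobutanoate | COC(=O)CCC(=O)N1C(=O)OC[C@@H]1Cc1ccccc1 | intermediate
5 | 3-(benzyloxy)-4-methoxybenzaldehyde | COc1ccc(C=O)cc1OCc1ccccc1 | starting material
6 | methyl (3R,4S)-3-{[(4S)-4-benzyl-2-oxo-1,3-oxazolidin-3-yl]carbonyl}-4-[3-(benzyloxy)-4-methoxyphenyl]-4-[(trimethylsilyl)oxy]butanoate | COC(=O)C[C@H]([C@H](O[Si](C)(C)C)c1ccc(OC)c(OCc2ccccc2)c1)C(=O)N1C(=O)OC[C@@H]1Cc1ccccc1 | intermediate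
7 | methyl (3R,4S)-3-{[(4S)-4-benzyl-2-oxo-1,3-oxazolidin-3-yl]carbonyl}-4-[3-(benzyloxy)-4-methoxyphenyl]-4-hydroxybutanoate | COC(=O)C[C@H]([C@H](O)c1ccc(OC)c(OCc2ccccc2)c1)C(=O)N1C(=O)OC[C@@H]1Cc1ccccc1 | intermediate
8 | (4S)-4-benzyl-3-{[(2S,3R)-2-[3-(benzyloxy)-4-methoxyphenyl]-5-oxooxolan-3-yl]carbonyl}-1,3-oxazolidin-2-one | O=C1O[C@H](c2ccc(OC)c(OCc3ccccc3)c2)[C@H](C(=O)N2C(=O)OC[C@@H]2Cc2ccccc2)C1 | intermediate
9 | lithium (2S,3R)-2-[3-(benzyloxy)-4-methoxyphenyl]-5-oxooxolane-3-carboperoxoate | [Li+].O=C1O[C@H](c2ccc(OC)c(OCc3ccccc3)c2)[C@H](C(=O)O[O-])C1 | intermediate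
10 | (2S,3R)-2-[3-(benzyloxy)-4-methoxyphenyl]-5-oxooxolane-3-carboxylic acid | O=C1O[C@H](c2ccc(OC)c(OCc3ccccc3)c2)[C@H](C(=O)O)C1 | intermediate
11 | [3-(benzyloxy)-4-methoxyphenyl]methanol | COc1ccc(CO)cc1OCc1ccccc1 | starting material
12 | 2-(benzyloxy)-4-(bromomethyl)-1-methoxybenzene | COc1ccc(CBr)cc1OCc1ccccc1 | intermediate
13 | disodium (2S,3R)-2-[3-(benzyloxy)-4-methoxyphenyl]-5-oxido-2,3-dihydrofuran-3-carboxylate | [Na+].[Na+].[O-]C1=C[C@@H](C([O-])=O)[C@@H](c2ccc(OC)c(OCc3ccccc3)c2)O1 | intermediate
14 | (2S,3R,4R)-4-[3-(benzyloxy)-4-methoxybenzyl]-2-[3-(benzyloxy)-4-methoxyphenyl]-5-oxooxolane-3-carboxylic acid | O=C1O[C@H](c2ccc(OC)c(OCc3ccccc3)c2)[C@H](C(=O)O)[C@H]1Cc1ccc(OC)c(OCc2ccccc2)c1 | intermediate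
15 | (3R,4S,5S)-3-[3-(benzyloxy)-4-methoxybenzyl]-5-[3-(benzyloxy)-4-methoxyphenyl]-4-(hydroxymethyl)oxolan-2-one | O=C1O[C@H](c2ccc(OC)c(OCc3ccccc3)c2)[C@H](CO)[C@H]1Cc1ccc(OC)c(OCc2ccccc2)c1 | intermediate
16 | [(2S,3S,4R)-4-[3-(benzyloxy)-4-methoxybenzyl]-2-[3-(benzyloxy)-4-methoxyphenyl]-5-oxooxolan-3-yl]methyl methanesulfonate | O=C1O[C@H](c2ccc(OC)c(OCc3ccccc3)c2)[C@H](COS(C)(=O)=O)[C@H]1Cc1ccc(OC)c(OCc2ccccc2)c1 | intermediate
17 | (2S,3R)-3-[3-(benzyloxy)-4-methoxybenzyl]-2-{(S)-[3-(benzyloxy)-4-methoxyphenyl](hydroxy)methyl}-4-hydroxybutyl methanesulfonate | OC[C@H](Cc1ccc(OC)c(OCc2ccccc2)c1)[C@@H](COS(C)(=O)=O)[C@H](O)c1ccc(OC)c(OCc2ccccc2)c1 | intermediate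
18 | (S)-[3-(benzyloxy)-4-methoxyphenyl]{(3S,4R)-4-[3-(benzyloxy)-4-methoxybenzyl]oxolan-3-yl}methanol | COc1ccc(C[C@H]2COC[C@H]2[C@H](O)c2ccc(OC)c(OCc3ccccc3)c2)cc1OCc1ccccc1 | intermediate
19 | 5-{[(3R,4S)-4-[(S)-hydroxy(3-hydroxy-4-methoxyphenyl)methyl]oxolan-3-yl]methyl}-2-methoxyphenol | COc1ccc(C[C@H]2COC[C@H]2[C@H](O)c2ccc(OC)c(O)c2)cc1O | target

Total step count: 9.
Longest linear sequence: 8 steps (steps 1, 2, 3, 5, 6, 7, 8, 9 from compound 1); step 4 is a one-step side branch.

**Steps most likely to fail**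

Step 2. The succinate imide lies outside the usual substrate range of the magnesium-catalysed anti-aldol: chelation or enolisation at the remote ester, slow turnover with the electron-rich aldehyde, or erosion of the anti selectivity may occur, and the acid-catalysed ring closure may ionise the benzylic carbinol. Fallback, setting out from 1 and returning at 8: N-acylation of 1 with pent-4-enoyl chloride (n-BuLi, THF, −78 °C) should give (4S)-4-benzyl-3-(pent-4-enoyl)-1,3-oxazolidin-2-one F1, a plain alkyl imide without a second carbonyl. The same magnesium-catalysed anti-aldol with 5 should give the trimethylsilyl ether of the anti-aldol adduct F2 and, after 1 M HCl/THF, the anti-aldol alcohol F3. Lemieux–Johnson cleavage of the terminal alkene (OsO4 cat., NaIO4, 2,6-lutidine, dioxane/H2O) should give the aldehyde directly in its ring-closed form, the five-membered lactol F4. Oxidation of this lactol (TEMPO cat., PhI(OAc)2, CH2Cl2) should give 8 without an acid-catalysed lactonisation.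

Step 5. The dianion may be poorly soluble or incompletely formed, proton transfer may lead to metalation next to the carboxylate followed by β-elimination of the ring oxygen (ring opening to an arylidene succinate), and the carboxylate may be O-benzylated. Fallback, setting out from 10 and returning at 15: borane reduction of the acid first (BH3·SMe2, THF) should give (4S,5S)-5-[3-(benzyloxy)-4-methoxyphenyl]-4-(hydroxymethyl)oxolan-2-one F5. Silylation (TBSCl, imidazole, DMF) should give the tert-butyldimethylsilyl ether F6. LDA (THF, −78 °C) should give the simple lithium lactone enolate F7, which should be benzylated by 12 trans to the silyloxymethyl group to give the 3,4-trans lactone silyl ether F8. Desilylation (TBAF, AcOH, THF, 0 °C) should then give 15.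

Step 8. Hydride may displace the mesylate or an alkoxide may eliminate it before the primary alkoxide is unmasked, and the benzylic alkoxide of the 1,3-hydroxy sulfonate may fragment instead of waiting for ring closure. Fallback, setting out from 15 and returning at 18: LiAlH4 (THF, 0 °C) should reduce the lactone to (2S,3R)-2-{(S)-[3-(benzyloxy)-4-methoxyphenyl](hydroxy)methyl}-3-[3-(benzyloxy)-4-methoxybenzyl]butane-1,4-diol F9. Bu2SnO (1 equiv, PhMe, reflux with removal of water) should engage the 1,3-diol made of the benzylic hydroxyl and the hydroxymethyl group on the adjacent carbon as the six-membered dibutylstannylene acetal F10. TsCl (1 equiv, CH2Cl2, 0 °C) should then sulfonylate its primary oxygen to give the primary tosylate F11. K2CO3 in MeOH should close the oxolane from the remaining primary hydroxyl to give 18; here the benzylic hydroxyl directs the activation instead of competing in the ring closure.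

Further compounds
F1 | step 2 | (4S)-4-benzyl-3-(pent-4-enoyl)-1,3-oxazolidin-2-one | C=CCCC(=O)N1C(=O)OC[C@@H]1Cc1ccccc1
F2 | step 2 | (4S)-4-benzyl-3-[(2R)-2-{(S)-[3-(benzyloxy)-4-methoxyphenyl][(trimethylsilyl)oxy]methyl}pent-4-enoyl]-1,3-oxazolidin-2-one | C=CC[C@H]([C@H](O[Si](C)(C)C)c1ccc(OC)c(OCc2ccccc2)c1)C(=O)N1C(=O)OC[C@@H]1Cc1ccccc1
F3 | step 2 | (4S)-4-benzyl-3-[(2R)-2-{(S)-[3-(benzyloxy)-4-methoxyphenyl](hydroxy)methyl}pent-4-enoyl]-1,3-oxazolidin-2-one | C=CC[C@H]([C@H](O)c1ccc(OC)c(OCc2ccccc2)c1)C(=O)N1C(=O)OC[C@@H]1Cc1ccccc1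
F4 | step 2 | (4S)-4-benzyl-3-{[(2S,3R)-2-[3-(benzyloxy)-4-methoxyphenyl]-5-hydroxyoxolan-3-yl]carbonyl}-1,3-oxazolidin-2-one (lactol, both anomers) | OC1O[C@H](c2ccc(OC)c(OCc3ccccc3)c2)[C@H](C(=O)N2C(=O)OC[C@@H]2Cc2ccccc2)C1
F5 | step 5 | (4S,5S)-5-[3-(benzyloxy)-4-methoxyphenyl]-4-(hydroxymethyl)oxolan-2-one | O=C1O[C@H](c2ccc(OC)c(OCc3ccccc3)c2)[C@H](CO)C1
F6 | step 5 | (4S,5S)-5-[3-(benzyloxy)-4-methoxyphenyl]-4-{[(tert-butyldimethylsilyl)oxy]methyl}oxolan-2-one | O=C1O[C@H](c2ccc(OC)c(OCc3ccccc3)c2)[C@H](CO[Si](C)(C)C(C)(C)C)C1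
F7 | step 5 | lithium (4S,5S)-5-[3-(benzyloxy)-4-methoxyphenyl]-4-{[(tert-butyldimethylsilyl)oxy]methyl}-4,5-dihydrofuran-2-olate | [Li+].[O-]C1=C[C@@H](CO[Si](C)(C)C(C)(C)C)[C@@H](c2ccc(OC)c(OCc3ccccc3)c2)O1
F8 | step 5 | (3R,4S,5S)-3-[3-(benzyloxy)-4-methoxybenzyl]-5-[3-(benzyloxy)-4-methoxyphenyl]-4-{[(tert-butyldimethylsilyl)oxy]methyl}oxolan-2-one | O=C1O[C@H](c2ccc(OC)c(OCc3ccccc3)c2)[C@H](CO[Si](C)(C)C(C)(C)C)[C@H]1Cc1ccc(OC)c(OCc2ccccc2)c1
F9 | step 8 | (2S,3R)-2-{(S)-[3-(benzyloxy)-4-methoxyphenyl](hydroxy)methyl}-3-[3-(benzyloxy)-4-methoxybenzyl]butane-1,4-diol | OC[C@H](Cc1ccc(OC)c(OCc2ccccc2)c1)[C@@H](CO)[C@H](O)c1ccc(OC)c(OCc2ccccc2)c1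
F10 | step 8 | 2,2-dibutyl-1,3,2-dioxastanninane (stannylene acetal) across the benzylic oxygen and the adjacent CH2O of F9, configuration unchanged | CCCC[Sn]1(CCCC)OC[C@H]([C@H](CO)Cc2ccc(OC)c(OCc3ccccc3)c2)[C@@H](c2ccc(OC)c(OCc3ccccc3)c2)O1
F11 | step 8 | (2S,3R)-3-[3-(benzyloxy)-4-methoxybenzyl]-2-{(S)-[3-(benzyloxy)-4-methoxyphenyl](hydroxy)methyl}-4-hydroxybutyl 4-methylbenzenesulfonate | OC[C@H](Cc1ccc(OC)c(OCc2ccccc2)c1)[C@@H](COS(=O)(=O)c1ccc(C)cc1)[C@H](O)c1ccc(OC)c(OCc2ccccc2)c1
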